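**Retrosynthetic overview**

1. The spiro tetrahydrofuran/2,3-dihydrofuran pair (C9–O–C13) comes last, from a dearomative intramolecular hydroalkoxylation of a 3-alkylfuran by the C9 tertiary alcohol (new cobalt-hydride step); C9–C11 comes from a 2-(furan-3-yl)ethylcerium reagent and a cis-decalone.
2. Ring A (C10–C1 bond, cis ring fusion) comes from intramolecular enolate alkylation of a 2,6-dimethylcyclohexanone carrying a Me2C(CH2)3Br arm on C5; C8 is set by kinetic protonation.
3. Key step: the six-membered ring B comes from a one-carbon ring expansion of a cyclopentanone (diazoethane insertion, 1,2-shift of C7). It inserts C8 with its methyl and moves the silyloxy group from β to γ of the ketone, so ring A can then be closed with base.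
4. C4–C5 comes from an iron-hydride (MHAT) Giese addition of 5-bromo-2-methylpent-2-ene to (R)-4-silyloxy-2-methylcyclopentenone, made from (R)-4-hydroxycyclopentenone by silylation, α-iodination and Stille methylation.
5. Ring order: five-membered carbocycle (bought, carries C6) → ring B by ring expansion → ring A by alkylation → furan attached → tetrahydrofuran and dihydrofuran rings together in the last step.

Assumption: the SMILES is taken as drawn, i.e. a cis-fused decalin with H-5, CH3-20, the 6-acetoxy group, H-8 and C11 on one face and O-9 and CH3-17 on the other (5R,6R,8R,9R,10S,13R; labdane numbering C1–C20 is used for atom labels); compounds 1, 5 and 10 are taken as purchasable and diazoethane is used as a freshly prepared ethereal reagent solution.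

**Route**

Step 1
Reactants: 1 (R)-4-hydroxycyclopent-2-en-1-one
Product: 2 (R)-4-[(tert-butyldimethylsilyl)oxy]cyclopent-2-en-1-one
Conditions: TBSCl, imidazole, CH2Cl2, 0 °C to rt
Reagents that add atoms: tert-butyldimethylsilyl chloride, CC(C)(C)[Si](C)(C)Cl
Why: Imidazole-buffered silylation of a secondary alcohol, mild enough to avoid β-elimination or racemisation of the γ-hydroxy enone; the stereocentre (future C6, R) is carried through unchanged.

Step 2
Reactants: 2 (R)-4-[(tert-butyldimethylsilyl)oxy]cyclopent-2-en-1-one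
Product: 3 (R)-4-[(tert-butyldimethylsilyl)oxy]-2-iodocyclopent-2-en-1-one
Conditions: I2, pyridine/CH2Cl2 (1:1), 0 °C to rt
Reagents that add atoms: iodine, [I][I]
Why: Pyridine-promoted α-iodination of an enone (conjugate addition of pyridine, iodination of the enolate, E1cB loss of pyridine), a standard operation on this silyloxy cyclopentenone that leaves C6 untouched.

Step 3
Reactants: 3 (R)-4-[(tert-butyldimethylsilyl)oxy]-2-iodocyclopent-2-en-1-one
Product: 4 (R)-4-[(tert-butyldimethylsilyl)oxy]-2-methylcyclopent-2-en-1-one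
Conditions: Me4Sn, Pd2(dba)3 (2.5 mol %), AsPh3, CuI (10 mol %), NMP, 60 °C
Reagents that add atoms: tetramethylstannane, C[Sn](C)(C)C
Why: Stille cross-coupling of the α-iodoenone under neutral conditions (zerovalent palladium, AsPh3/CuI acceleration) installs the future C20 methyl without base-induced loss of the silyloxy group.

Step 4
Reactants: 4 (R)-4-[(tert-butyldimethylsilyl)oxy]-2-methylcyclopent-2-en-1-one; 5 5-bromo-2-methylpent-2-ene
Product: 6 (2R,3S,4R)-3-(5-bromo-2-methylpentan-2-yl)-4-[(tert-butyldimethylsilyl)oxy]-2-methylcyclopentan-1-one (C2 epimer also formed)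
Conditions: Fe(acac)3 (30 mol %), PhSiH3 (2.5 equiv), 5 (3 equiv), EtOH/ethylene glycol (5:1), 60 °C
Reagents that add atoms: none
Why: MHAT reductive olefin coupling (Giese addition): an iron hydride from Fe(acac)3 and PhSiH3 gives H• to the alkene CH of 5, the tertiary radical Me2C•(CH2)3Br adds to the enone β-carbon anti to the neighbouring OTBS group (sets C5, 3S, trans to C6–O), and the α-keto radical is reduced and protonated; the alkyl bromide is inert and the C2 epimer ratio is irrelevant because this centre becomes an enolate in step 6.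

Step 5
Reactants: 6 (2R,3S,4R)-3-(5-bromo-2-methylpentan-2-yl)-4-[(tert-butyldimethylsilyl)oxy]-2-methylcyclopentan-1-one
Product: 7 (3S,4R)-3-(5-bromo-2-methylpentan-2-yl)-4-[(tert-butyldimethylsilyl)oxy]-2,6-dimethylcyclohexan-1-one (epimers at C2 and C6)
Conditions: CH3CHN2 (1.5 equiv, Et2O solution), Sc(OTf)3 (10 mol %), toluene, −78 °C
Reagents that add atoms: diazoethane, CC=[N+]=[N-]
Why: Key ring expansion by Sc(OTf)3-catalysed diazoalkane–ketone homologation (Tiffeneau–Demjanov-type 1,2-shift with loss of N2): diazoethane adds to the activated carbonyl and the less substituted, less hindered CH2 (C7) migrates in preference to the methyl-bearing carbon flanked by the tert-alkyl arm, so CH(CH3) (C8 and C17) is inserted between C9 and C7; the α,α′-dimethylcyclohexanone formed is too hindered to insert again, the silyloxy group ends up γ to the ketone (no E1cB pathway in step 6), and both α-centres are reset in step 6.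

Step 6
Reactants: 7 (3S,4R)-3-(5-bromo-2-methylpentan-2-yl)-4-[(tert-butyldimethylsilyl)oxy]-2,6-dimethylcyclohexan-1-one
Product: 9 (2R,4R,4aR,8aS)-4-[(tert-butyldimethylsilyl)oxy]-2,5,5,8a-tetramethyloctahydronaphthalen-1(2H)-one, via potassium enolate 8 (not isolated)
Conditions: KH (2.5 equiv), THF, 0 °C to rt; then −78 °C, 2,6-di-tert-butyl-4-methylphenol (4 equiv); pH 7 buffer
Reagents that add atoms: none
Why: Intramolecular enolate C-alkylation (6-exo-tet): the two enolates interconvert by proton exchange with ketone present during the reaction and only the C10 enolate can cyclise; A(1,2) strain with the C10 methyl holds the bulky C5 arm pseudoaxial, so the bromide is delivered to the same face and the decalin is cis-fused (C10, S); excess KH then converts the product into its only possible enolate 8, and kinetic protonation by the bulky phenol on the convex face (opposite the axial C1–C10 bond of ring A) sets C8 as the contra-thermodynamic 2R epimer.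

Step 7
Reactants: 10 2-(furan-3-yl)ethan-1-ol
Product: 11 3-(2-iodoethyl)furan
Conditions: I2, PPh3, imidazole, CH2Cl2, 0 °C to rt
Reagents that add atoms: iodine, [I][I]
Why: Appel-type iodination (SN2 displacement of the alkoxyphosphonium by iodide) of a primary alcohol under imidazole buffering that the furan tolerates.

Step 8
Reactants: 9 (2R,4R,4aR,8aS)-4-[(tert-butyldimethylsilyl)oxy]-2,5,5,8a-tetramethyloctahydronaphthalen-1(2H)-one; 11 3-(2-iodoethyl)furan
Product: 14 (1R,2R,4R,4aR,8aS)-4-[(tert-butyldimethylsilyl)oxy]-1-[2-(furan-3-yl)ethyl]-2,5,5,8a-tetramethyldecahydronaphthalen-1-ol, via 2-(furan-3-yl)ethyllithium 12 (not isolated), via dichloro[2-(furan-3-yl)ethyl]cerium 13 (not isolated)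
Conditions: 11 (3 equiv), t-BuLi (6.3 equiv), Et2O, −78 °C; CeCl3 (anhydrous), THF, −78 °C; then 9, −78 to −30 °C; aq NH4Cl
Reagents that add atoms: none
Why: Iodine–lithium exchange and transmetalation to the weakly basic organocerium allow 1,2-addition to the hindered, enolisable ketone without epimerising C8; attack is expected on the convex face, axially past H-5 and H-7 and away from the axial C1 and C17 groups that block the other face, which places C11 cis to CH3-20 and the new hydroxyl trans to it (C9, R).

Step 9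
Reactants: 14 (1R,2R,4R,4aR,8aS)-4-[(tert-butyldimethylsilyl)oxy]-1-[2-(furan-3-yl)ethyl]-2,5,5,8a-tetramethyldecahydronaphthalen-1-ol
Product: 16 (1R,3R,4R,4aS,8aR)-4-[2-(furan-3-yl)ethyl]-4-hydroxy-3,4a,8,8-tetramethyldecahydronaphthalen-1-yl acetate, via diol 15 (not isolated)
Conditions: TBAF (1.5 equiv), THF, 45 °C; then Ac2O (4 equiv), Et3N, DMAP (0.1 equiv), rt
Reagents that add atoms: acetic anhydride, CC(=O)OC(C)=O
Why: Fluoride desilylation followed in the same flask by DMAP-catalysed acetylation, selective for the secondary C6 hydroxyl because the tertiary C9 hydroxyl is too hindered to acylate at room temperature; no stereocentre is touched.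

Step 10
Reactants: 16 (1R,3R,4R,4aS,8aR)-4-[2-(furan-3-yl)ethyl]-4-hydroxy-3,4a,8,8-tetramethyldecahydronaphthalen-1-yl acetate
Product: 17 (5R,6R,8R,9R,10S,13R)-9,13:15,16-diepoxylabd-14-en-6-yl acetate (target)
Conditions: Co(salen) [C36H52CoN2O2, trans-N,N′-bis(3,5-di-tert-butylsalicylidene)cyclohexane-1,2-diaminatocobalt] (10 mol %, the enantiomer matched to 13R), N-fluoro-2,4,6-trimethylpyridinium tetrafluoroborate (1.2 equiv), PhSiH3 (1.2 equiv), 2,4,6-collidine (1 equiv), PhCF3, 0 °C
Reagents that add atoms: none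
Why: Proposed new method: dearomative Markovnikov hydroalkoxylation of the furan C2=C3 bond by MHAT and radical-polar crossover, in which the cobalt hydride formed from the divalent cobalt salen complex, the N-fluoropyridinium oxidant and the silane transfers H• to the furan α-carbon next to the alkyl group (C16), the resulting tertiary oxygen-conjugated allyl radical at C13 is captured and oxidised to a cationic alkylcobalt species (the equivalent of the C16-protonated furan) and is displaced 5-exo by the C9 hydroxyl before it loses a proton, so the spiro ether forms irreversibly in a collidine-buffered medium where the acid-catalysed equilibrium (which favours the furan) is shut off; the chiral salen ligand is relied on to select the C13 face (13R, with the catalyst enantiomer chosen by trial and the C13 epimer separable); closest known reaction type: cobalt-salen/N-fluoropyridinium/silane MHAT hydroalkoxylation of unactivated alkenes and its enantioselective variants, not yet shown on a heteroaromatic C=C bond.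

**Compound list**

1 | (R)-4-hydroxycyclopent-2-en-1-one | O[C@@H]1CC(=O)C=C1 | starting material
2 | (R)-4-[(tert-butyldimethylsilyl)oxy]cyclopent-2-en-1-one | CC(C)(C)[Si](C)(C)O[C@@H]1CC(=O)C=C1 | intermediate
3 | (R)-4-[(tert-butyldimethylsilyl)oxy]-2-iodocyclopent-2-en-1-one | CC(C)(C)[Si](C)(C)O[C@@H]1CC(=O)C(I)=C1 | intermediate
4 | (R)-4-[(tert-butyldimethylsilyl)oxy]-2-methylcyclopent-2-en-1-one | CC(C)(C)[Si](C)(C)O[C@@H]1CC(=O)C(C)=C1 | intermediate
5 | 5-bromo-2-methylpent-2-ene | CC(C)=CCCBr | starting material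
6 | (2R,3S,4R)-3-(5-bromo-2-methylpentan-2-yl)-4-[(tert-butyldimethylsilyl)oxy]-2-methylcyclopentan-1-one (major epimer drawn) | CC(C)(C)[Si](C)(C)O[C@@H]1CC(=O)[C@H](C)[C@H]1C(C)(C)CCCBr | intermediate
7 | (3S,4R)-3-(5-bromo-2-methylpentan-2-yl)-4-[(tert-butyldimethylsilyl)oxy]-2,6-dimethylcyclohexan-1-one (C2/C6 epimers, left open) | CC(C)(C)[Si](C)(C)O[C@@H]1CC(C)C(=O)C(C)[C@H]1C(C)(C)CCCBr | intermediate
8 | potassium (4R,4aR,8aS)-4-[(tert-butyldimethylsilyl)oxy]-2,5,5,8a-tetramethyl-3,4,4a,5,6,7,8,8a-octahydronaphthalen-1-olate | CC(C)(C)[Si](C)(C)O[C@@H]1CC(C)=C([O-])[C@@]2(C)CCCC(C)(C)[C@@H]12.[K+] | intermediate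
9 | (2R,4R,4aR,8aS)-4-[(tert-butyldimethylsilyl)oxy]-2,5,5,8a-tetramethyloctahydronaphthalen-1(2H)-one (cis-fused) | CC(C)(C)[Si](C)(C)O[C@@H]1C[C@@H](C)C(=O)[C@@]2(C)CCCC(C)(C)[C@@H]12 | intermediate
10 | 2-(furan-3-yl)ethan-1-ol | OCCc1ccoc1 | starting material
11 | 3-(2-iodoethyl)furan | ICCc1ccoc1 | intermediate
12 | 2-(furan-3-yl)ethyllithium | [Li]CCc1ccoc1 | intermediate
13 | dichloro[2-(furan-3-yl)ethyl]cerium | Cl[Ce](Cl)CCc1ccoc1 | intermediate
14 | (1R,2R,4R,4aR,8aS)-4-[(tert-butyldimethylsilyl)oxy]-1-[2-(furan-3-yl)ethyl]-2,5,5,8a-tetramethyldecahydronaphthalen-1-ol | CC(C)(C)[Si](C)(C)O[C@@H]1C[C@@H](C)[C@](O)(CCc3ccoc3)[C@@]2(C)CCCC(C)(C)[C@@H]12 | intermediate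
15 | (1R,2R,4R,4aR,8aS)-1-[2-(furan-3-yl)ethyl]-2,5,5,8a-tetramethyldecahydronaphthalene-1,4-diol | O[C@@H]1C[C@@H](C)[C@](O)(CCc3ccoc3)[C@@]2(C)CCCC(C)(C)[C@@H]12 | intermediate
16 | (1R,3R,4R,4aS,8aR)-4-[2-(furan-3-yl)ethyl]-4-hydroxy-3,4a,8,8-tetramethyldecahydronaphthalen-1-yl acetate | CC(=O)O[C@@H]1C[C@@H](C)[C@](O)(CCc3ccoc3)[C@@]2(C)CCCC(C)(C)[C@@H]12 | intermediate
17 | (5R,6R,8R,9R,10S,13R)-9,13:15,16-diepoxylabd-14-en-6-yl acetate (cis-fused decalin) | CC(=O)O[C@@H]1C[C@@H](C)[C@]2(CC[C@]3(C=COC3)O2)[C@@]2(C)CCCC(C)(C)[C@@H]12 | target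

**Step count and risks**

Total steps: 10. Longest linear sequence: 9 (steps 1–6 and 8–10, from compound 1).

Step 5, ring expansion. The risk is that the methyl-bearing carbon migrates instead of C7 (the β-silyloxy group lowers the migratory aptitude of C7), or that the ketone is sluggish toward diazoethane. The fallback sets out from 6 and comes back at 7, and fixes the insertion site by the position of an enol ether instead of by migratory aptitude. Kinetic enolisation of 6 on the CH2 side with internal quench (LiN(i-Pr)2, TMSCl, THF, −78 °C) gives the trimethylsilyl enol ether F1. Ethylidene transfer (CH3CHI2, Et2Zn, CH2Cl2, 0 °C) gives the methyl-substituted siloxycyclopropane F2. FeCl3 in DMF (Saegusa–Ito oxidative cleavage of the internal cyclopropane bond, a radical ring enlargement) gives the ring-enlarged β-chloro ketone F3. NaOAc in MeOH eliminates HCl to the 2-methylcyclohex-2-enone F4, and H2 over Pd/C in EtOAc saturates it to 7.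

Step 6, ring A closure and C8 protonation. The cyclisation itself is well precedented; the weak point is the face selectivity of the kinetic protonation, since the required 2R epimer is the less stable one by my conformational estimate. The fallback sets out from 7 and comes back at 9, and sets C8 by hydroxyl-directed hydrogenation instead. KOt-Bu in t-BuOH/THF closes ring A under thermodynamic control and gives the 2-epimeric cis-decalone F5. IBX in DMSO at 70 °C dehydrogenates it to the enone F6. TBAF frees the hydroxy enone F7. Hydrogenation with [Ir(cod)(PCy3)(py)]PF6 (H2, CH2Cl2) delivers both hydrogens syn to the C6 hydroxyl and gives the hydroxy ketone F8 with the 2R methyl. TBSOTf/2,6-lutidine at −78 °C then returns 9.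

Step 10, the proposed dearomative hydroalkoxylation. The risks are slow hydrogen-atom transfer to the aromatic furan, proton loss from the cationic intermediate back to the furan, attack of the hydroxyl at C16 after hydrogen delivery to C15 (six-membered acetal), further reaction of the enol ether product, and poor C13 control. The fallback uses known chemistry, sets out from 14 (the acetate of 16 would not survive the hydride step) and comes back at 17. Photooxygenation of the furan (O2, tetraphenylporphyrin, hν, i-Pr2NEt, CH2Cl2, −78 °C) gives the γ-hydroxybutenolide F9. NaBH4 in EtOH followed by acidification gives the β-substituted butenolide F10. DBU in toluene brings about the reversible intramolecular oxa-Michael addition of the C9 hydroxyl to C13 and gives the spiro lactone F11; the 13R epimer is separated and the other is re-equilibrated. i-Bu2AlH at −78 °C gives the lactol F12. MsCl/Et3N (0 °C to reflux) dehydrates it to the silyl-protected spiro enol ether F13. TBAF followed in the same flask by Ac2O/Et3N/DMAP passes through the free alcohol F14 to 17.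

**Further compounds**

F1 | step 5 | trimethylsilyl enol ether of 6 (enol double bond toward the ring CH2) | CC(C)(C)[Si](C)(C)O[C@@H]1C=C(O[Si](C)(C)C)[C@H](C)[C@H]1C(C)(C)CCCBr
F2 | step 5 | 6-methyl-1-(trimethylsilyloxy)bicyclo[3.1.0]hexane derived from F1 | CC(C)(C)[Si](C)(C)O[C@@H]1C2C(C)C2(O[Si](C)(C)C)[C@H](C)[C@H]1C(C)(C)CCCBr
F3 | step 5 | ring-enlarged β-chloro ketone (3-chloro-2,6-dimethylcyclohexanone core) | CC(C)(C)[Si](C)(C)O[C@@H]1C(Cl)C(C)C(=O)C(C)[C@H]1C(C)(C)CCCBr
F4 | step 5 | (4R,5S)-5-(5-bromo-2-methylpentan-2-yl)-4-[(tert-butyldimethylsilyl)oxy]-2,6-dimethylcyclohex-2-en-1-one | CC(C)(C)[Si](C)(C)O[C@@H]1C=C(C)C(=O)C(C)[C@H]1C(C)(C)CCCBr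
F5 | step 6 | (2S,4R,4aR,8aS)-4-[(tert-butyldimethylsilyl)oxy]-2,5,5,8a-tetramethyloctahydronaphthalen-1(2H)-one | CC(C)(C)[Si](C)(C)O[C@@H]1C[C@H](C)C(=O)[C@@]2(C)CCCC(C)(C)[C@@H]12
F6 | step 6 | (4R,4aR,8aS)-4-[(tert-butyldimethylsilyl)oxy]-2,5,5,8a-tetramethyl-4a,5,6,7,8,8a-hexahydronaphthalen-1(4H)-one | CC(C)(C)[Si](C)(C)O[C@@H]1C=C(C)C(=O)[C@@]2(C)CCCC(C)(C)[C@@H]12
F7 | step 6 | (4R,4aR,8aS)-4-hydroxy-2,5,5,8a-tetramethyl-4a,5,6,7,8,8a-hexahydronaphthalen-1(4H)-one | O[C@@H]1C=C(C)C(=O)[C@@]2(C)CCCC(C)(C)[C@@H]12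
F8 | step 6 | (2R,4R,4aR,8aS)-4-hydroxy-2,5,5,8a-tetramethyloctahydronaphthalen-1(2H)-one | O[C@@H]1C[C@@H](C)C(=O)[C@@]2(C)CCCC(C)(C)[C@@H]12
F9 | step 10 | 6-silyloxy-9,16-dihydroxylabd-13-en-15,16-olide (γ-hydroxybutenolide, C16 epimers) | CC(C)(C)[Si](C)(C)O[C@@H]1C[C@@H](C)[C@](O)(CCC3=CC(=O)OC3O)[C@@]2(C)CCCC(C)(C)[C@@H]12
F10 | step 10 | 6-silyloxy-9-hydroxylabd-13-en-15,16-olide (butenolide) | CC(C)(C)[Si](C)(C)O[C@@H]1C[C@@H](C)[C@](O)(CCC3=CC(=O)OC3)[C@@]2(C)CCCC(C)(C)[C@@H]12
F11 | step 10 | (13R)-6-silyloxy-9,13-epoxylabdan-15,16-olide (spiro lactone) | CC(C)(C)[Si](C)(C)O[C@@H]1C[C@@H](C)[C@]2(CC[C@]3(CC(=O)OC3)O2)[C@@]2(C)CCCC(C)(C)[C@@H]12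
F12 | step 10 | (13R)-6-silyloxy-9,13:15,16-diepoxylabdan-15-ol (lactol, C15 epimers) | CC(C)(C)[Si](C)(C)O[C@@H]1C[C@@H](C)[C@]2(CC[C@]3(CC(O)OC3)O2)[C@@]2(C)CCCC(C)(C)[C@@H]12
F13 | step 10 | (13R)-6-[(tert-butyldimethylsilyl)oxy]-9,13:15,16-diepoxylabd-14-ene | CC(C)(C)[Si](C)(C)O[C@@H]1C[C@@H](C)[C@]2(CC[C@]3(C=COC3)O2)[C@@]2(C)CCCC(C)(C)[C@@H]12
F14 | step 10 | (13R)-9,13:15,16-diepoxylabd-14-en-6-ol | O[C@@H]1C[C@@H](C)[C@]2(CC[C@]3(C=COC3)O2)[C@@]2(C)CCCC(C)(C)[C@@H]12
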